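**Route outline**

Side-chain atoms are labelled C1' (on coumarin C3) to C10'. The retrosynthesis cuts C8'–C9' first (isobutyl Grignard on a (Z)-enal), then C3–C1', which a [3,3] shift traces back to the O–C3' bond of a 4-coumarinyl allyl ether, and last C2'–C3' (alkenylchromium addition to an aldehyde from neryl acetate).
The enabling feature is the unit C3(pyranone ring)–C1'H(CH3)–C2'(CH3)=C3'H beside the C4 hydroxyl: the C3–C1' bond, the only stereocentre and the E alkene all descend from one C3' carbinol.
Forward, no ring is formed (the coumarin bicycle is bought); the chain is joined in the order C2'–C3', O–C3', C3–C1', C8'–C9'.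
Stereochemistry: CBS reduction sets the (S)-C3' carbinol, the Mitsunobu step inverts it to the R ether, and the Claisen shift relays it suprafacially to (S)-C1' while creating (E)-C2'=C3'. The (Z)-C6'=C7' alkene comes from neryl acetate and the E-butenyl terminus from (E)-2-bromo-2-butene.

Key step: step 7

Assumption: in the CBS reduction the 1-methylprop-1-enyl group is taken as the large ketone substituent, so the (R)-catalyst is assigned to the S carbinol; if the sense proved opposite, the (S)-catalyst would be used.

**Route**

Step 1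
Reactants: 1 neryl acetate
Product: 2 racemic 6,7-epoxyneryl acetate [(Z)-5-(3,3-dimethyloxiran-2-yl)-3-methylpent-2-en-1-yl acetate]
Conditions: mCPBA (1.05 equiv), NaHCO3, CH2Cl2, 0 °C
Reagents that add atoms: mCPBA (3-chloroperoxybenzoic acid), OOC(=O)c1cccc(Cl)c1
Why: Prilezhaev epoxidation, in which the electrophilic peracid should take the more electron-rich distal alkene because the C2=C3 alkene is deactivated by the allylic acetoxy group; the racemic epoxide centre disappears in step 2.

Step 2
Reactants: 2 racemic 6,7-epoxyneryl acetate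
Product: 4 (Z)-3-methyl-6-oxohex-2-en-1-yl acetate, via 6,7-dihydroxy-6,7-dihydroneryl acetate 3 (not isolated)
Conditions: H5IO6 (1.2 equiv), THF–H2O, 0 °C to rt
Reagents that add atoms: none
Why: Periodic acid opens the epoxide to the vicinal diol 3 (water entering at the tertiary carbon) and cleaves it at once (Malaprade glycol cleavage) to the aldehyde and acetone, conditions that the acetate and the isolated Z alkene should tolerate.

Step 3
Reactants: 4 (Z)-3-methyl-6-oxohex-2-en-1-yl acetate; 5 (E)-2-bromo-2-butene (methyl groups cis)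
Product: 7 racemic (2Z,7E)-6-hydroxy-3,7-dimethylnona-2,7-dien-1-yl acetate, via (E)-but-2-en-2-ylchromium dichloride 6 (not isolated)
Conditions: CrCl2 (4 equiv), NiCl2 (2 mol %), 5 (3 equiv), DMF, rt
Reagents that add atoms: (E)-2-bromo-2-butene (5), C/C=C(\C)Br
Why: Nozaki–Hiyama–Kishi reaction, in which zerovalent nickel formed in situ inserts into the C–Br bond with retention of alkene geometry and transmetalation gives the alkenyl derivative 6 of trivalent chromium, which adds to the aldehyde but not to the acetate; the new carbinol centre is racemic and is erased in step 4.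

Step 4
Reactants: 7 racemic (2Z,7E)-6-hydroxy-3,7-dimethylnona-2,7-dien-1-yl acetate
Product: 8 (2Z,7E)-3,7-dimethyl-6-oxonona-2,7-dien-1-yl acetate
Conditions: Dess–Martin periodinane (1.3 equiv), CH2Cl2, 0 °C to rt
Reagents that add atoms: none
Why: Dess–Martin oxidation of a secondary allylic alcohol to the enone is fast and mild, there is no epimerisable centre, and the E trisubstituted enone and the allylic acetate should not react.

Step 5
Reactants: 8 (2Z,7E)-3,7-dimethyl-6-oxonona-2,7-dien-1-yl acetate
Product: 9 (2Z,6S,7E)-6-hydroxy-3,7-dimethylnona-2,7-dien-1-yl acetate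
Conditions: (R)-2-methyl-CBS-oxazaborolidine [(3aR)-1-methyl-3,3-diphenyltetrahydro-1H,3H-pyrrolo[1,2-c][1,3,2]oxazaborole, 0.2 equiv], catecholborane (1.8 equiv), toluene, −78 °C; aq. NaOH work-up
Reagents that add atoms: none
Why: Corey–Bakshi–Shibata reduction, in which the ketone binds the oxazaborolidine–borane complex with the 1-methylpropenyl group as the large substituent so that the (R)-catalyst should deliver hydride to the face giving the S carbinol, while catecholborane at low temperature leaves both alkenes and the acetate untouched.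

Step 6
Reactants: 9 (2Z,6S,7E)-6-hydroxy-3,7-dimethylnona-2,7-dien-1-yl acetate; 10 4-hydroxy-7-methoxycoumarin
Product: 11 (2Z,6R,7E)-6-[(7-methoxy-2-oxo-2H-chromen-4-yl)oxy]-3,7-dimethylnona-2,7-dien-1-yl acetate
Conditions: 10 (1.5 equiv), PPh3 (1.5 equiv), DIAD (1.5 equiv, added last), THF, 0 °C to rt
Reagents that add atoms: 4-hydroxy-7-methoxycoumarin (10), COc1ccc2c(O)cc(=O)oc2c1
Why: Mitsunobu reaction, in which PPh3 and DIAD activate the carbinol oxygen of 9 and the coumarin 4-olate (pKa about 5) displaces it by SN2 with inversion, turning the S carbinol into the R ether; any 2-alkoxychromone regioisomer from the ambident anion would carry the same R centre and rearrange to the same product in step 7.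

Step 7
Reactants: 11 (2Z,6R,7E)-6-[(7-methoxy-2-oxo-2H-chromen-4-yl)oxy]-3,7-dimethylnona-2,7-dien-1-yl acetate
Product: 13 (2Z,6E,8S)-8-(4-hydroxy-7-methoxy-2-oxo-2H-chromen-3-yl)-3,7-dimethylnona-2,6-dien-1-yl acetate, via chroman-2,4-dione keto tautomer 12 (not isolated)
Conditions: degassed toluene (0.02 M), 110 °C, sealed base-washed vessel
Reagents that add atoms: none
Why: On heating, the O–C3' bond of 11 should break while C3 of the pyranone ring bonds to C1' in a concerted, suprafacial [3,3] sigmatropic shift through the six-centre array C3=C4–O–C3'–C2'=C1', and the chroman-2,4-dione 12 so formed enolises to the 4-hydroxycoumarin, which makes the step irreversible. The closest known reaction type is the thermal Claisen rearrangement of 4-allyloxycoumarins, combined with the 1,3-chirality transfer familiar from Johnson-type syntheses of trisubstituted alkenes from 2-methyl secondary allylic alcohols. No ring is closed. The new stereocentre C1' is controlled by the ether carbon C3': oxygen departs from and carbon arrives on the same face of the allyl unit, so with the C4' chain pseudo-equatorial and the (E)-butenyl terminus the R ether maps onto (S)-C1', and the same arrangement delivers the (E)-C2'=C3' alkene. The step needs complete chirality transfer and E selectivity, which the substrate should secure because a pseudo-axial C4' chain would clash with the benzo ring carbon C4a on C4, whereas chair or boat topology and the face of the heterocycle do not matter since C3 ends trigonal. It also needs the concerted path to outrun ion-pair [1,3] scrambling, the abnormal Claisen shift and dihydrofuran closure, for which the apolar acid-free medium, high dilution and the lowest workable temperature are chosen; the secondary, 2-methyl-substituted ether should rearrange well below the temperatures that primary allyl coumarinyl ethers require.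

Step 8
Reactants: 13 (2Z,6E,8S)-8-(4-hydroxy-7-methoxy-2-oxo-2H-chromen-3-yl)-3,7-dimethylnona-2,6-dien-1-yl acetate
Product: 14 4-hydroxy-3-[(2S,3E,7Z)-9-hydroxy-3,7-dimethylnona-3,7-dien-2-yl]-7-methoxy-2H-chromen-2-one
Conditions: K2CO3 (3 equiv), MeOH, 0 °C to rt; then aq. citric acid to pH 3–4
Reagents that add atoms: none
Why: Base-catalysed transesterification (Zemplén-type methanolysis) should remove the primary allylic acetate, while the 4-hydroxycoumarin, ionised under these conditions, resists attack of methoxide on the lactone and C1' is not acidic enough to epimerise.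

Step 9
Reactants: 14 4-hydroxy-3-[(2S,3E,7Z)-9-hydroxy-3,7-dimethylnona-3,7-dien-2-yl]-7-methoxy-2H-chromen-2-one
Product: 15 (2Z,6E,8S)-8-(4-hydroxy-7-methoxy-2-oxo-2H-chromen-3-yl)-3,7-dimethylnona-2,6-dienal
Conditions: activated MnO2 (20 equiv), CH2Cl2, rt, dark; used at once
Reagents that add atoms: none
Why: Allylic oxidation with MnO2 should touch only the primary allylic alcohol, stop at the aldehyde and, being neutral and heterogeneous, keep the Z geometry as in the oxidation of nerol to neral, the enol and the C2'=C3' alkene being inert.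

Step 10
Reactants: 15 (2Z,6E,8S)-8-(4-hydroxy-7-methoxy-2-oxo-2H-chromen-3-yl)-3,7-dimethylnona-2,6-dienal; 16 isobutylmagnesium bromide
Product: 18 4-hydroxy-3-[(2S,3E,7Z)-9-hydroxy-3,7,11-trimethyldodeca-3,7-dien-2-yl]-7-methoxy-2H-chromen-2-one (both C8' epimers), via bromomagnesium coumarin-4-olate enal 17 (not isolated)
Conditions: iBuMgBr (3.0 equiv), THF, −78 to −40 °C; then aq. citric acid
Reagents that add atoms: isobutylmagnesium bromide (16), CC(C)C[Mg]Br
Why: Grignard 1,2-addition, in which the first equivalent turns the acidic 4-hydroxyl into the magnesium olate 17 that shields the lactone and the hard alkylmagnesium reagent then adds to the carbonyl carbon of the β,β-disubstituted enal at low temperature; the new C8' carbinol centre is left uncontrolled because step 11 removes it.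

Step 11
Reactants: 18 4-hydroxy-3-[(2S,3E,7Z)-9-hydroxy-3,7,11-trimethyldodeca-3,7-dien-2-yl]-7-methoxy-2H-chromen-2-one
Product: 19 4-hydroxy-7-methoxy-3-[(2S,3E,7Z)-3,7,11-trimethyl-9-oxododeca-3,7-dien-2-yl]-2H-chromen-2-one (CNP0223069.2)
Conditions: activated MnO2 (20 equiv), CH2Cl2, rt, dark
Reagents that add atoms: none
Why: Allylic oxidation with MnO2 should convert both C8' epimers into the single enone under neutral conditions that avoid Z to E isomerisation and leave the enol, the C2'=C3' alkene and the C1' centre untouched.

**Compound list**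

1 | neryl acetate | CC(C)=CCC/C(C)=C\COC(C)=O | starting material
2 | racemic 6,7-epoxyneryl acetate | CC1(C)OC1CC/C(C)=C\COC(C)=O | intermediate
3 | 6,7-dihydroxy-6,7-dihydroneryl acetate (racemic, not isolated) | CC(C)(O)C(O)CC/C(C)=C\COC(C)=O | intermediate
4 | (Z)-3-methyl-6-oxohex-2-en-1-yl acetate | O=CCC/C(C)=C\COC(C)=O | intermediate
5 | (E)-2-bromo-2-butene | C/C=C(\C)Br | starting material
6 | (E)-but-2-en-2-ylchromium dichloride (not isolated) | C/C=C(\C)[Cr](Cl)Cl | intermediate
7 | racemic (2Z,7E)-6-hydroxy-3,7-dimethylnona-2,7-dien-1-yl acetate | C/C=C(\C)C(O)CC/C(C)=C\COC(C)=O | intermediate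
8 | (2Z,7E)-3,7-dimethyl-6-oxonona-2,7-dien-1-yl acetate | C/C=C(\C)C(=O)CC/C(C)=C\COC(C)=O | intermediate
9 | (2Z,6S,7E)-6-hydroxy-3,7-dimethylnona-2,7-dien-1-yl acetate | C/C=C(\C)[C@@H](O)CC/C(C)=C\COC(C)=O | intermediate
10 | 4-hydroxy-7-methoxycoumarin | COc1ccc2c(O)cc(=O)oc2c1 | starting material
11 | (2Z,6R,7E)-6-[(7-methoxy-2-oxo-2H-chromen-4-yl)oxy]-3,7-dimethylnona-2,7-dien-1-yl acetate | C/C=C(\C)[C@H](Oc1cc(=O)oc2cc(OC)ccc12)CC/C(C)=C\COC(C)=O | intermediate
12 | 3-substituted 7-methoxychroman-2,4-dione, keto tautomer of 13 (both C3 epimers, not isolated) | COc1ccc2C(=O)C([C@@H](C)/C(C)=C/CC/C(C)=C\COC(C)=O)C(=O)Oc2c1 | intermediate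
13 | (2Z,6E,8S)-8-(4-hydroxy-7-methoxy-2-oxo-2H-chromen-3-yl)-3,7-dimethylnona-2,6-dien-1-yl acetate | COc1ccc2c(O)c([C@@H](C)/C(C)=C/CC/C(C)=C\COC(C)=O)c(=O)oc2c1 | intermediate
14 | 4-hydroxy-3-[(2S,3E,7Z)-9-hydroxy-3,7-dimethylnona-3,7-dien-2-yl]-7-methoxy-2H-chromen-2-one | COc1ccc2c(O)c([C@@H](C)/C(C)=C/CC/C(C)=C\CO)c(=O)oc2c1 | intermediate
15 | (2Z,6E,8S)-8-(4-hydroxy-7-methoxy-2-oxo-2H-chromen-3-yl)-3,7-dimethylnona-2,6-dienal | COc1ccc2c(O)c([C@@H](C)/C(C)=C/CC/C(C)=C\C=O)c(=O)oc2c1 | intermediate
16 | isobutylmagnesium bromide | CC(C)C[Mg]Br | starting material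
17 | bromomagnesium 4-olate of enal 15 (not isolated) | COc1ccc2c(O[Mg]Br)c([C@@H](C)/C(C)=C/CC/C(C)=C\C=O)c(=O)oc2c1 | intermediate
18 | 4-hydroxy-3-[(2S,3E,7Z)-9-hydroxy-3,7,11-trimethyldodeca-3,7-dien-2-yl]-7-methoxy-2H-chromen-2-one (C8' epimers) | COc1ccc2c(O)c([C@@H](C)/C(C)=C/CC/C(C)=C\C(O)CC(C)C)c(=O)oc2c1 | intermediate
19 | 4-hydroxy-7-methoxy-3-[(2S,3E,7Z)-3,7,11-trimethyl-9-oxododeca-3,7-dien-2-yl]-2H-chromen-2-one (CNP0223069.2) | COc1ccc2c(O)c([C@@H](C)/C(C)=C/CC/C(C)=C\C(=O)CC(C)C)c(=O)oc2c1 | target

**Count and risks**

Total step count: 11. Longest linear sequence: 11 steps (neryl acetate 1 to target 19); compounds 5, 10 and 16 are bought.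

Steps most likely to fail:

Step 6. The activated carbinol is a hindered, 2-methyl-substituted secondary allylic centre, so displacement may partly proceed by SN2' attack, by C-alkylation of the ambident coumarin anion, or through an allyl cation ion pair that erodes the enantiomeric purity. The fallback sets out from ketone 8 and coumarin 10 and avoids breaking the C3'–O bond altogether. Reduction of 8 with the (S)-catalyst under the conditions of step 5 should give the enantiomeric carbinol (2Z,6R,7E)-6-hydroxy-3,7-dimethylnona-2,7-dien-1-yl acetate F1. Coumarin 10 is converted with POCl3 into 4-chloro-7-methoxycoumarin F2. The lithium alkoxide of F1 (LiHMDS, THF, −78 °C, where it should not attack the acetate) adds to C4 of F2 and expels chloride (addition–elimination at a vinylogous acyl chloride). This proceeds with retention at C3' and comes back to the route at ether 11.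

Step 7. The concerted shift may be overtaken by ionisation of the allylic C–O bond (scrambling or elimination), and the freshly formed enol may undergo the abnormal Claisen shift or add to the C2'=C3' alkene. The fallback sets out from ether 11 and traps the enol as it forms: heating in toluene with Ac2O and NaOAc (acylative Claisen trapping) should give the enol acetate (2Z,6E,8S)-8-(4-acetoxy-7-methoxy-2-oxo-2H-chromen-3-yl)-3,7-dimethylnona-2,6-dien-1-yl acetate F3, which lacks the free hydroxyl those side reactions need. The methanolysis of step 8 then removes both acetyl groups and the fallback comes back to the route at alcohol 14.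

Step 11. Oxidation of the hindered Z secondary allylic alcohol on MnO2 may be slow, the acidic enol may bind to the oxidant, and long contact may allow Z to E isomerisation of the enone. The fallback sets out from alcohol 18 and masks the enol so that a homogeneous oxidant can be used. MOMCl and iPr2NEt at 0 °C should alkylate the acidic 4-hydroxyl in preference to the neutral carbinol, giving 3-[(2S,3E,7Z)-9-hydroxy-3,7,11-trimethyldodeca-3,7-dien-2-yl]-7-methoxy-4-(methoxymethoxy)-2H-chromen-2-one F4. Dess–Martin oxidation buffered with NaHCO3 then gives the enone 7-methoxy-4-(methoxymethoxy)-3-[(2S,3E,7Z)-3,7,11-trimethyl-9-oxododeca-3,7-dien-2-yl]-2H-chromen-2-one F5. Brief treatment with dilute HCl in MeOH at 0 °C cleaves the vinylogous-ester MOM group and comes back to the route at target 19.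

**Further compounds**

F1 | step 6 | (2Z,6R,7E)-6-hydroxy-3,7-dimethylnona-2,7-dien-1-yl acetate | C/C=C(\C)[C@H](O)CC/C(C)=C\COC(C)=O
F2 | step 6 | 4-chloro-7-methoxycoumarin | COc1ccc2c(Cl)cc(=O)oc2c1
F3 | step 7 | (2Z,6E,8S)-8-(4-acetoxy-7-methoxy-2-oxo-2H-chromen-3-yl)-3,7-dimethylnona-2,6-dien-1-yl acetate | COc1ccc2c(OC(C)=O)c([C@@H](C)/C(C)=C/CC/C(C)=C\COC(C)=O)c(=O)oc2c1
F4 | step 11 | 3-[(2S,3E,7Z)-9-hydroxy-3,7,11-trimethyldodeca-3,7-dien-2-yl]-7-methoxy-4-(methoxymethoxy)-2H-chromen-2-one | COCOc1c([C@@H](C)/C(C)=C/CC/C(C)=C\C(O)CC(C)C)c(=O)oc2cc(OC)ccc12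
F5 | step 11 | 7-methoxy-4-(methoxymethoxy)-3-[(2S,3E,7Z)-3,7,11-trimethyl-9-oxododeca-3,7-dien-2-yl]-2H-chromen-2-one | COCOc1c([C@@H](C)/C(C)=C/CC/C(C)=C\C(=O)CC(C)C)c(=O)oc2cc(OC)ccc12
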